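**Plan**

- Retrosynthetic cuts, in order: the four O-masks of the naphthazarin (back to a tetra-MOM naphthalene), then the C2–C1′ bond between ring and side chain, then the C1′–Cl and C1′–O bonds of a 1-chloroalkyl isovalerate (back to an aldehyde and isovaleryl chloride).
- Enabling feature: C1′ carries the isovaleryloxy group and is bonded directly to ring carbon C2. Both atoms are electrophilic in their natural precursors (an aryl iodide carbon and an aldehyde-derived chloro ester carbon), so nickel with Mn as terminal reductant can join them with the ester already in place.
- Forward order: the bicyclic core is taken intact from naphthazarin (reduction, four MOM ethers, one ortho-iodination). The chain comes from 4-methylpent-3-en-1-ol by oxidation and acyl chloride addition. The halves are joined in one coupling, and the naphthazarin is unmasked in two steps.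
- Stereochemistry: the only stereocentre, C1′ (S), is created in the coupling from the racemic chloro ester under a chiral bi(oxazoline)–nickel catalyst (enantioconvergent, catalyst control). No later step breaks a bond at C1′.

Key step: step 6

Assumption: the sense of induction of the nickel catalyst cannot be predicted with confidence; the ligand enantiomer is chosen, by a first trial, to deliver the S ester.
Assumption: naphthazarins are rapidly interconverting tautomers (double proton shift across the two peri O–H···O=C pairs), so the final compound is the same whichever ring is oxidised in step 7; it is written in the tautomer of the target structure.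

Step 1
Reactants: 1 naphthazarin (5,8-dihydroxy-1,4-naphthoquinone)
Product: 2 2,3-dihydronaphthazarin (5,8-dihydroxy-2,3-dihydronaphthalene-1,4-dione, the stable keto tautomer of naphthalene-1,4,5,8-tetrol)
Conditions: Na2S2O4 (aq), EtOAc, rt, N2; organic phase dried and concentrated under N2
Reagents that add atoms: none
Why: Dithionite reduction of a quinone to its hydroquinone is standard, and the leuco compound of naphthazarin is an isolable solid in its diketo form.

Step 2
Reactants: 2 2,3-dihydronaphthazarin
Product: 3 1,4,5,8-tetrakis(methoxymethoxy)naphthalene
Conditions: NaH (6 equiv), MOMCl (6 equiv), DMF, 0 °C to rt, Ar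
Reagents that add atoms: chloromethyl methyl ether (MOMCl), COCCl
Why: NaH enolises the diketone to the aromatic tetra-phenoxide, which the hard electrophile MOMCl alkylates on oxygen (Williamson etherification), the same reductive-alkylation logic that gives the tetramethyl ether of this ring system.

Step 3
Reactants: 3 1,4,5,8-tetrakis(methoxymethoxy)naphthalene
Product: 5 2-iodo-1,4,5,8-tetrakis(methoxymethoxy)naphthalene, via aryllithium 4 (not isolated)
Conditions: s-BuLi (1.1 equiv), N,N,N′,N′-tetramethylethylenediamine, THF, −78 °C; then I2, THF, −78 °C to rt
Reagents that add atoms: iodine, II; sec-butyllithium, [Li]C(C)CC (supplies only the lithium of intermediate 4)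
Why: Directed ortho-metalation next to an OMOM group is reliable, the four free ring positions are equivalent by symmetry so only one monolithio species can form, and iodine traps it as the aryl iodide.

Step 4
Reactants: 6 4-methylpent-3-en-1-ol
Product: 7 4-methylpent-3-enal
Conditions: Dess–Martin periodinane (1.2 equiv), CH2Cl2, 0 °C to rt; cold NaHCO3 wash, dried solution used at once
Reagents that add atoms: none
Why: Dess–Martin oxidation works without base and is the usual way to reach a β,γ-unsaturated aldehyde without moving the double bond into conjugation.

Step 5
Reactants: 7 4-methylpent-3-enal; 8 isovaleryl chloride (3-methylbutanoyl chloride)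
Product: 9 1-chloro-4-methylpent-3-en-1-yl 3-methylbutanoate (racemic)
Conditions: ZnCl2 (2 mol %), CH2Cl2, −20 to 0 °C, strictly dry; volatiles removed, used without chromatography
Reagents that add atoms: none
Why: Lewis-acid-catalysed addition of an acyl chloride across an aldehyde carbonyl gives the 1-chloroalkyl ester rapidly at low temperature, and the low catalyst loading and temperature are chosen to leave the trisubstituted alkene untouched; the racemic product is what the next step requires.

Step 6
Reactants: 5 2-iodo-1,4,5,8-tetrakis(methoxymethoxy)naphthalene; 9 1-chloro-4-methylpent-3-en-1-yl 3-methylbutanoate (racemic, 1.8 equiv)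
Product: 10 (S)-4-methyl-1-[1,4,5,8-tetrakis(methoxymethoxy)naphthalen-2-yl]pent-3-en-1-yl 3-methylbutanoate
Conditions: NiBr2(MeOCH2CH2OMe) (10 mol %), chiral 4,4′-di(heptan-4-yl)-4,4′,5,5′-tetrahydro-2,2′-bioxazole (12 mol %, enantiomer chosen for the S configuration of 10), Mn powder (3 equiv), NaI (0.5 equiv), N,N-dimethylacetamide/THF, 0 °C to rt, Ar
Reagents that add atoms: none
Why: Proposed new method: zerovalent nickel carrying the chiral bi(oxazoline) should insert into the C–I bond of 5 to give an aryl complex of divalent nickel, while a monovalent nickel species abstracts the halogen from 9 (or from the 1-iodoalkyl ester formed from it by Finkelstein exchange with NaI) to give a planar α-acyloxyalkyl radical in which the configuration of the racemate is erased; capture of this radical gives trivalent nickel, reductive elimination forms C2–C1′, and Mn returns the metal to its low-valent state. The closest known reaction types are the nickel-catalysed reductive coupling of aryl halides with 1-chloroalkyl esters and the enantioconvergent nickel couplings of racemic secondary α-haloalkyl electrophiles under chiral bis(oxazoline) ligands; the new element is their combination on an ortho-alkoxy, electron-rich aryl iodide. No ring closes. The one new stereocentre, C1′, is set as S by the ligand (catalyst control) at radical capture and reductive elimination, helped by coordination of the ester carbonyl, which holds the radical in the chiral pocket. Cross-selectivity over homocoupling rests on the two different activation modes (two-electron oxidative addition for the aryl iodide, halogen abstraction for the chloro ester), the chloro ester is used in excess to cover hydrolysis and dimerisation, and the radical has no fast escape because 3-exo closure onto the homoallylic alkene is reversible and unproductive. The MOM ethers, the ester and the alkene should be inert to Mn and low-valent nickel.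

Step 7
Reactants: 10 (S)-4-methyl-1-[1,4,5,8-tetrakis(methoxymethoxy)naphthalen-2-yl]pent-3-en-1-yl 3-methylbutanoate
Product: 11 (S)-1-[1,4-bis(methoxymethoxy)-5,8-dioxo-5,8-dihydronaphthalen-2-yl]-4-methylpent-3-en-1-yl 3-methylbutanoate
Conditions: (NH4)2Ce(NO3)6 (2.2 equiv), MeCN/H2O, 0 °C, short reaction time
Reagents that add atoms: water, O
Why: Oxidative dealkylation of a para-dialkoxyarene by (NH4)2Ce(NO3)6 (arene radical cation, ipso attack of water, loss of the O-alkyl group) stops at the mono-quinone because the second ring is then deactivated, and it is expected in the unsubstituted ring, whose ethers are better conjugated and which is not flanked by the bulky, inductively withdrawing 1-acyloxyalkyl group; oxidation of the other ring would give a ring isomer that converges on the same naphthazarin in step 8, so the regiochemistry need not be controlled, and the side-chain alkene and ester should tolerate the brief cold exposure.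

Step 8
Reactants: 11 (S)-1-[1,4-bis(methoxymethoxy)-5,8-dioxo-5,8-dihydronaphthalen-2-yl]-4-methylpent-3-en-1-yl 3-methylbutanoate
Product: 13 isovalerylalkannin, via naphthazarin tautomer 12 (not isolated)
Conditions: NaHSO4·SiO2, CH2Cl2, rt; filtration
Reagents that add atoms: none
Why: Acid-catalysed acetal hydrolysis of the two aryl MOM ethers, eased by the peri carbonyl groups and run on a solid acid without nucleophilic solvent so that the ester, the alkene and C1′ are spared, frees the naphthazarin as tautomer 12, whose fast double proton shift across the peri O–H···O=C pairs gives the compound in the tautomer of the target, 13.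

**Compound list**

1 | naphthazarin (5,8-dihydroxy-1,4-naphthoquinone) | O=C1C=CC(=O)c2c(O)ccc(O)c12 | starting material
2 | 2,3-dihydronaphthazarin (5,8-dihydroxy-2,3-dihydronaphthalene-1,4-dione) | O=C1CCC(=O)c2c(O)ccc(O)c12 | intermediate
3 | 1,4,5,8-tetrakis(methoxymethoxy)naphthalene | COCOc1ccc(OCOC)c2c(OCOC)ccc(OCOC)c12 | intermediate
4 | [1,4,5,8-tetrakis(methoxymethoxy)naphthalen-2-yl]lithium | [Li]c1cc(OCOC)c2c(OCOC)ccc(OCOC)c2c1OCOC | intermediate
5 | 2-iodo-1,4,5,8-tetrakis(methoxymethoxy)naphthalene | COCOc1cc(I)c(OCOC)c2c(OCOC)ccc(OCOC)c12 | intermediate
6 | 4-methylpent-3-en-1-ol | CC(C)=CCCO | starting material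
7 | 4-methylpent-3-enal | CC(C)=CCC=O | intermediate
8 | isovaleryl chloride (3-methylbutanoyl chloride) | CC(C)CC(Cl)=O | starting material
9 | 1-chloro-4-methylpent-3-en-1-yl 3-methylbutanoate (racemic) | CC(C)=CCC(Cl)OC(=O)CC(C)C | intermediate
10 | (S)-4-methyl-1-[1,4,5,8-tetrakis(methoxymethoxy)naphthalen-2-yl]pent-3-en-1-yl 3-methylbutanoate | CC(C)=CC[C@H](OC(=O)CC(C)C)c1cc(OCOC)c2c(OCOC)ccc(OCOC)c2c1OCOC | intermediate
11 | (S)-1-[1,4-bis(methoxymethoxy)-5,8-dioxo-5,8-dihydronaphthalen-2-yl]-4-methylpent-3-en-1-yl 3-methylbutanoate | CC(C)=CC[C@H](OC(=O)CC(C)C)c1cc(OCOC)c2C(=O)C=CC(=O)c2c1OCOC | intermediate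
12 | (S)-1-(1,4-dihydroxy-5,8-dioxo-5,8-dihydronaphthalen-2-yl)-4-methylpent-3-en-1-yl 3-methylbutanoate (first-formed naphthazarin tautomer) | CC(C)=CC[C@H](OC(=O)CC(C)C)c1cc(O)c2C(=O)C=CC(=O)c2c1O | intermediate
13 | isovalerylalkannin, (S)-1-(5,8-dihydroxy-1,4-dioxo-1,4-dihydronaphthalen-2-yl)-4-methylpent-3-en-1-yl 3-methylbutanoate | CC(C)=CC[C@H](OC(=O)CC(C)C)C1=CC(=O)c2c(O)ccc(O)c2C1=O | target

**Step count**

Total: 8 steps. Longest linear sequence: 6 steps (steps 1, 2, 3, 6, 7, 8); the chain branch (steps 4 and 5) joins at step 6.

**Steps most likely to fail**

Step 6. Oxidative addition and reductive elimination at the ortho-alkoxy, electron-rich aryl nickel centre may be too slow, so that radical dimerisation, hydrodehalogenation of the arene and hydrolysis or elimination of the chloro ester take over. Enantio-induction at radical capture may also be poor. The fallback uses known chemistry and sets out from 3 and 7. Compound 3 is lithiated as in step 3 to 4, which is added to aldehyde 7 (THF, −78 °C, water quench) to give racemic 4-methyl-1-[1,4,5,8-tetrakis(methoxymethoxy)naphthalen-2-yl]pent-3-en-1-ol F1. Dess–Martin oxidation (CH2Cl2, 0 °C) gives 4-methyl-1-[1,4,5,8-tetrakis(methoxymethoxy)naphthalen-2-yl]pent-3-en-1-one F2. Corey–Bakshi–Shibata reduction follows, with (R)-1-methyl-3,3-diphenyltetrahydro-1H,3H-pyrrolo[1,2-c][1,3,2]oxazaborole (catalytic) and catecholborane in toluene at −78 °C. The aryl group acts as the large substituent, so this should deliver (S)-4-methyl-1-[1,4,5,8-tetrakis(methoxymethoxy)naphthalen-2-yl]pent-3-en-1-ol F3. Acylation with 8 (Et3N, catalytic 4-(dimethylamino)pyridine, CH2Cl2, 0 °C) returns to the route at 10.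

Step 5. The Lewis acid may activate the acyl chloride toward the trisubstituted alkene (Kondakov-type acylation), adventitious HCl may add to that alkene, or the β,γ double bond may migrate into conjugation before the carbonyl is captured. The fallback removes the Lewis acid and sets out from 7 and 8. Halide exchange of 8 with Me3SiBr gives 3-methylbutanoyl bromide F4, which is distilled. Acyl bromides add to aliphatic aldehydes without a catalyst, so F4 and 7 in CH2Cl2 at −20 °C should give racemic 1-bromo-4-methylpent-3-en-1-yl 3-methylbutanoate F5. F5 takes the place of 9 in the nickel coupling with 5 (conditions of step 6, NaI omitted) and the route is rejoined at 10.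

Step 7. Single-electron oxidation may not stop at the ring: (NH4)2Ce(NO3)6 may attack the trisubstituted alkene, or the acidic medium may ionise the benzylic C–O bond with loss of the ester or of configuration. The fallback reverses the order of unmasking and sets out from 10. All four MOM groups are removed with NaHSO4·SiO2 in degassed CH2Cl2 under argon to give (S)-4-methyl-1-(1,4,5,8-tetrahydroxynaphthalen-2-yl)pent-3-en-1-yl 3-methylbutanoate F6. This is not stored: the cold solution is opened to air at once, and autoxidation of the hydroquinone by O2 needs no metal oxidant. The route is rejoined at 13. Keeping this stage cold and short limits loss of isovalerate from the leuco form through a quinone methide.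

**Further compounds**

F1 | step 6 | 4-methyl-1-[1,4,5,8-tetrakis(methoxymethoxy)naphthalen-2-yl]pent-3-en-1-ol (racemic) | CC(C)=CCC(O)c1cc(OCOC)c2c(OCOC)ccc(OCOC)c2c1OCOC
F2 | step 6 | 4-methyl-1-[1,4,5,8-tetrakis(methoxymethoxy)naphthalen-2-yl]pent-3-en-1-one | CC(C)=CCC(=O)c1cc(OCOC)c2c(OCOC)ccc(OCOC)c2c1OCOC
F3 | step 6 | (S)-4-methyl-1-[1,4,5,8-tetrakis(methoxymethoxy)naphthalen-2-yl]pent-3-en-1-ol | CC(C)=CC[C@H](O)c1cc(OCOC)c2c(OCOC)ccc(OCOC)c2c1OCOC
F4 | step 5 | 3-methylbutanoyl bromide | CC(C)CC(Br)=O
F5 | step 5 | 1-bromo-4-methylpent-3-en-1-yl 3-methylbutanoate (racemic) | CC(C)=CCC(Br)OC(=O)CC(C)C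
F6 | step 7 | (S)-4-methyl-1-(1,4,5,8-tetrahydroxynaphthalen-2-yl)pent-3-en-1-yl 3-methylbutanoate | CC(C)=CC[C@H](OC(=O)CC(C)C)c1cc(O)c2c(O)ccc(O)c2c1O
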